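The choice to make is how the charge goes in: everything together in delta, electrophile by feed in theta or in portions in alpha, or free base by a cold feed in epsilon.

| flask | electrophile | free base | protonated nucleophile | scavenger | temperature | remark | time |
|---|---|---|---|---|---|---|---|
| north-west | 0.18 M | 0.80 equiv | 3 equiv | 0.80 equiv | 25 °C | run made earlier |  |
| east | 0.18 M | 0.80 equiv | 3 equiv | 1.2 equiv | 25 °C | run made earlier |  |
| epsilon | 0.18 M | 0.800 equiv (fed, over 20 min) | 3.00 equiv | 0.800 equiv |  | the addition at −15 °C, then warmed to 25 °C; the feed brings no volume worth counting | 25 min |
| delta | 0.18 M | 0.800 equiv | 3.00 equiv | 0.800 equiv | 25 °C | everything together at the start | 25 min |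
| theta | 0.18 M (fed, over 20 min) | 0.800 equiv | 3.00 equiv | 0.800 equiv | 25 °C | all else is in the flask from the start; the feed brings no volume worth counting | 25 min |
| alpha | 0.18 M (in portions, 3, over 20 min) | 0.800 equiv | 3.00 equiv | 0.800 equiv | 25 °C | first portion at the start, last at 20 min | 25 min |

| run | time / min | target / % |
|---|---|---|
| north-west | 0.833 | 2.5 |
| north-west | 2.50 | 7.2 |
| north-west | 4.00 | 10.9 |
| north-west | 6.00 | 15.0 |
| north-west | 10.0 | 20.7 |
| north-west | 12.0 | 23.0 |
| north-west | 15.0 | 25.3 |
| east | 0.250 | 0.3 |
| east | 0.833 | 2.8 |
| east | 1.33 | 4.2 |
| east | 2.00 | 6.1 |
| east | 3.00 | 9.0 |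
| east | 4.00 | 10.7 |
| east | 5.00 | 12.9 |

(standard deviation of a reading: 0.3 percentage points)

- which flask leads in amount of target, in percent of the electrophile charged ("all alike" within 1.5 percentage points) (epsilon / delta / theta / alpha / all alike)
- how much target is there at the end, in percent of the electrophile charged: epsilon
- how much target is there at the end, in percent of the electrophile charged: delta
- how much target is there at the end, in percent of the electrophile charged: theta
- how much target is there at the end, in percent of the electrophile charged: alpha

- a species is counted by the electrophile in it: one side product counts as two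
- amounts and yields of acid set free count idle adduct too
- candidate steps: electrophile + nucleophile -> acid set free + target; nucleophile + acid set free <-> protonated nucleophile; acid set free + free base <-> salt of the base; nucleophile + acid set free <-> idle adduct; acid set free + scavenger -> scavenged by-product; electrophile + target -> side product
- the earlier runs do not show what temperature does; that part of a forecast is a guess

The rate follows [electrophile][nucleophile]. The first north-west reading gives a start rate of 0.0300 min⁻¹ as a fraction of the charge. Two factors slow it. One is the electrophile share left. The other comes from the balance of free base, here the limiting reagent for nucleophile supply. Free base frees nucleophile one for one, each target spends one nucleophile, and its acid takes back a second. With scavenger set aside, the balance reaches nil at the base stop, 40.0% target, and the nucleophile factor is the share of that stop unused. Setting scavenger aside rests on the readings: at 4.00 min, north-west shows 10.9% and east 10.7%, despite more scavenger in east.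

At north-west's last reading the factors are 74.7% and 36.8%, together 0.275. The last interval reads 0.255 of the start rate. Integrated, the logarithm of the first factor over the second grows in step with time, at 0.0473 min⁻¹. My own reckoning carries this to 25 min for delta, which has the same charges, and gives 1.18 on that logarithm and 31.6% target. The unslowed start rate would give 75.0%. Feeding lowers the electrophile factor early in theta and alpha. Epsilon's cold stage remains a guess.

The forecast, on the ground that “each target's acid reprotonates a second nucleophile”, names delta: delta 32% (29.5% to 35%), theta 25% (22% to 28%), alpha 25% (22% to 28%), epsilon 15% (10% to 22%).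

The flasks give delta in the lead: delta 32.7%, theta 26.6%, alpha 26.2%, epsilon 13.2%.

    electrophile + nucleophile → acid set free + target (k = 0.00400 L mol⁻¹ s⁻¹, Ea = 72.0 kJ mol⁻¹)
    nucleophile + acid set free ⇌ protonated nucleophile, settled at all times (K = 670 L mol⁻¹, ΔH = −58.0 kJ mol⁻¹)
    acid set free + free base ⇌ salt of the base, settled at all times (K = 5000 L mol⁻¹, ΔH = −79.0 kJ mol⁻¹)
    nucleophile + acid set free ⇌ idle adduct, settled at all times (K = 1.80 L mol⁻¹, ΔH = −25.0 kJ mol⁻¹)
    acid set free + scavenger → scavenged by-product (k = 0.0230 L mol⁻¹ s⁻¹, Ea = 71.0 kJ mol⁻¹)
    electrophile + target → side product (k = 0.00120 L mol⁻¹ s⁻¹, Ea = 63.0 kJ mol⁻¹)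
    (constants at 25 °C)

Delta's 32.7% stands below the base stop of 40.0% and near the reckoned 31.6%. A neighbour of delta has electrophile at 0.045 M, with equivalents and time held. Its base stop stays 40.0%, while the logarithm scales with the charge to 0.296, which gives 14.6% target. That neighbour gives 17.2% target, with 1.33% side product and 81.5% electrophile left.

The data stem from a simulated flask with constants of no real substance, noise included.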